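The ten-membered carbocycle (C1–C10, germacrane numbering) is not closed directly: C1 and C10 are first tied through sulfur in an eleven-membered thiacycle, and a Ramberg–Bäcklund reaction then extrudes SO2, contracts the ring and creates the C1=C10 enoate in one operation. The step exploits that C10 carries the ester carbon C14, so the sulfonyl-ester carbon alone is chlorinated, and that a ten-membered ring accepts only the cis-fused episulfone, which delivers the ring-cis C1=C10 bond. The precursor is a cyclic α-sulfonyl ester assembled from a lyxonolactone-derived dioxolanyl radical (C8–C10, C14), an (S)-butenolide (C5–C7, C11, C12) and a formyl ylide (C1–C4, C15).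

Key step: step 13

Remark: germacrane numbering is used throughout (ring C1–C10; lactone C11, C12 (C=O), C13 (=CH2); ester carbon C14; hydroxymethyl carbon C15); compounds 1, 4 and 8 are assumed purchasable; C10 of 17–19 is epimerisable or quaternary and is written without configuration.

Step 1
Reactants: 1 2,3-O-isopropylidene-D-lyxono-1,4-lactone
Product: 2 2,3-O-isopropylidene-D-lyxaro-1,4-lactone (free C5 carboxylic acid)
Conditions: TEMPO (0.2 equiv), PhI(OAc)2 (2.2 equiv), MeCN–H2O (1:1), rt
Reagents that add atoms: water, O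
Why: Oxoammonium (TEMPO) oxidation in wet acetonitrile should take the only free primary alcohol through the aldehyde hydrate to the acid, leaving lactone and acetonide untouched.

Step 2
Reactants: 2 2,3-O-isopropylidene-D-lyxaro-1,4-lactone (free C5 carboxylic acid)
Product: 3 methyl ester of 2
Conditions: MeI, K2CO3, DMF, 0 °C → rt
Reagents that add atoms: iodomethane, CI
Why: SN2 O-alkylation of the carboxylate gives the methyl ester (the future C14 ester) under conditions too mild to open the lactone.

Step 3
Reactants: 3 methyl ester of 2; 4 (S)-5-(hydroxymethyl)furan-2(5H)-one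
Product: 6 Giese adduct (hydroxymethyl γ-lactone carrying the trans C8/C9 acetonide and the C10 hydroxy ester), via lithium carboxylate 5 (not isolated)
Conditions: LiOH·H2O (1.0 equiv), DMSO–H2O (9:1), 0 °C; then 4 (1.5 equiv), KH2PO4 (1.5 equiv), [Ir(dF(CF3)ppy)2(dtbbpy)]PF6 (1 mol %), 450 nm LED, rt
Reagents that add atoms: none
Why: One equivalent of hydroxide should open the strained cis-fused lactone faster than it cleaves the methyl ester, and photoredox decarboxylation of the α-alkoxy carboxylate gives the C8 dioxolanyl radical for a decarboxylative Giese addition to the butenolide, in which C8 is set by attack trans to the C9 substituent on the dioxolane (cis-lyxo becomes the threo C8/C9 pattern) and C7 by attack anti to the C6 hydroxymethyl group.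

Step 4
Reactants: 6 Giese adduct
Product: 7 C5 aldehyde
Conditions: TEMPO (0.1 equiv), PhI(OAc)2 (1.1 equiv), CH2Cl2, rt
Reagents that add atoms: none
Why: TEMPO/PhI(OAc)2 oxidation in dry dichloromethane is selective for primary over secondary alcohols, so the C5 aldehyde should form while the C10 α-hydroxy ester stays.

Step 5
Reactants: 8 (4-bromobutyl)triphenylphosphonium bromide
Product: 9 [4-(tritylsulfanyl)butyl]triphenylphosphonium bromide
Conditions: Ph3CSH, K2CO3, DMF, rt
Reagents that add atoms: triphenylmethanethiol, SC(c1ccccc1)(c1ccccc1)c1ccccc1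
Why: SN2 S-alkylation of the thiolate by the primary bromide installs the future ring sulfur in a form that survives ylide chemistry, carbonate being too weak to deprotonate the phosphonium salt.

Step 6
Reactants: 9 [4-(tritylsulfanyl)butyl]triphenylphosphonium bromide
Product: 10 2-(triphenyl-λ5-phosphanylidene)-5-(tritylsulfanyl)pentanal
Conditions: NaHMDS (2.1 equiv), THF, −78 °C; HCO2Et, −78 °C → rt
Reagents that add atoms: ethyl formate, CCOC=O
Why: C-Formylation of the non-stabilised phosphonium ylide with ethyl formate (ylide acylation), followed by deprotonation, gives the stabilised α-substituted formyl ylide carrying C15.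

Step 7
Reactants: 7 C5 aldehyde; 10 2-(triphenyl-λ5-phosphanylidene)-5-(tritylsulfanyl)pentanal
Product: 11 trisubstituted enal (C4=C5, CHO trans to C6)
Conditions: toluene, 70 °C
Reagents that add atoms: none
Why: Wittig olefination with the stabilised formyl ylide should place the formyl group (C15) trans to C6 and the C3 chain cis to C6, which is the ring-cis C4=C5 geometry of the target, under neutral conditions that spare the epimerisable C6.

Step 8
Reactants: 11 trisubstituted enal
Product: 12 C15 allylic alcohol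
Conditions: NaBH4, CeCl3·7H2O, MeOH, −40 °C
Reagents that add atoms: none
Why: Luche reduction delivers hydride 1,2 to the enal only, leaving lactone, ester and alkene.

Step 9
Reactants: 12 C15 allylic alcohol
Product: 13 C15 TBDPS ether
Conditions: TBDPSCl, imidazole, CH2Cl2, 0 °C
Reagents that add atoms: tert-butyl(chloro)diphenylsilane, CC(C)(C)[Si](Cl)(c1ccccc1)c1ccccc1
Why: Silylation with the bulky chlorosilane is selective for the primary allylic C15 hydroxyl over the hindered secondary C10 hydroxyl.

Step 10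
Reactants: 13 C15 TBDPS ether
Product: 14 C10 triflate
Conditions: Tf2O, 2,6-lutidine, CH2Cl2, −78 °C
Reagents that add atoms: trifluoromethanesulfonic anhydride, O=S(=O)(OS(=O)(=O)C(F)(F)F)C(F)(F)F
Why: O-Sulfonylation of the α-hydroxy ester activates C10 for SN2 displacement, the hindered trityl sulfide and the other groups being inert at −78 °C.

Step 11
Reactants: 14 C10 triflate
Product: 16 eleven-membered cyclic sulfide (S between C1 and C10), via thiol 15 (not isolated)
Conditions: CF3CO2H (10 vol %), iPr3SiH, CH2Cl2, 0 °C; then iPr2NEt, MeCN (0.002 M), 0 °C → rt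
Reagents that add atoms: none
Why: Acidolysis with silane trapping removes the S-trityl group and the thiol then displaces the α-triflyloxy ester intramolecularly (SN2 thioetherification at high dilution, inversion at C10, whose configuration is later destroyed), closing the thiacycle.

Step 12
Reactants: 16 eleven-membered cyclic sulfide
Product: 17 cyclic sulfone
Conditions: (NH4)6Mo7O24·4H2O (10 mol %), 30 % H2O2, EtOH, 0 °C → rt
Reagents that add atoms: hydrogen peroxide, OO
Why: Molybdate-catalysed peroxide oxidation takes the sulfide to the sulfone and should not epoxidise the trisubstituted alkene.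

Step 13
Reactants: 17 cyclic sulfone
Product: 20 ten-membered diene ester (ring-cis C1=C10), via α-chloro sulfone 18 (not isolated), via episulfone 19 (not isolated)
Conditions: KOtBu (1.05 equiv), C2Cl6 (1.05 equiv), THF, −78 → 0 °C; then KOtBu (2.5 equiv), −78 → −20 °C
Reagents that add atoms: none
Why: Ramberg–Bäcklund reaction: the first equivalent of base deprotonates only C10 (flanked by sulfonyl and the C14 ester) and hexachloroethane chlorinates it, then tert-butoxide removes an α′ proton at C1, the carbanion displaces chloride at C10 in a 3-exo-tet 1,3-elimination to the episulfone, and cheletropic loss of SO2 joins C1 and C10 as the alkene, so the eleven-membered thiacycle contracts to the ten-membered carbocycle. The closest known reaction types are Ramberg–Bäcklund contractions of macrocyclic sulfones and the halogenation/rearrangement of α-sulfonyl esters to α,β-unsaturated esters. No stereocentre is formed; the C1=C10 geometry follows from the episulfone, which on a ten-membered ring can only be cis-fused (C2 and C9 cis) and whose C1–H is epimerisable, and this ring-cis isomer is also the preferred enoate geometry (ester cis to H1). The step needs site selectivity for C10 in the halogenation, which the C14 ester secures, and an α′ carbanion without a β-leaving group, which is why sulfur bridges C1/C10 and not C4/C5 next to the lactone oxygen. The acetonide ties O9 against elimination from the C10 anion, and lactone, silyl ether and the C4=C5 alkene should tolerate tert-butoxide at low temperature.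

Step 14
Reactants: 20 ten-membered diene ester
Product: 23 α-methylene lactone, via Mannich base 21 (not isolated), via ammonium iodide 22 (not isolated)
Conditions: LDA, THF, −78 °C; CH2=NMe2+ I−, −78 °C → rt; then MeI, CH2Cl2, rt; then aq. NaHCO3
Reagents that add atoms: N,N-dimethylmethyleneiminium iodide, C=[N+](C)C.[I-]
Why: Kinetic lactone enolate formation (the enoate γ-hydrogens at C2 lie trans to the ester carbonyl), Mannich reaction with Eschenmoser's salt, N-methylation and Hofmann-type elimination install the C11=C13 methylene.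

Step 15
Reactants: 23 α-methylene lactone
Product: 24 C8/C9 diol
Conditions: AcOH–H2O (4:1), 50 °C
Reagents that add atoms: none
Why: Mild acid hydrolysis of the isopropylidene acetal frees the diol while the TBDPS ether, both unsaturated esters and the α-methylene lactone should persist.

Step 16
Reactants: 24 C8/C9 diol
Product: 25 9-O-acetate
Conditions: Ac2O (1.1 equiv), pyridine, CH2Cl2, −20 °C
Reagents that add atoms: acetic anhydride, CC(=O)OC(C)=O
Why: Acetylation is expected at the allylic C9 hydroxyl, flanked by the planar C10, in preference to the C8 hydroxyl buttressed by the C7 ring-fusion carbon.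

Step 17
Reactants: 25 9-O-acetate
Product: 26 8-O-methacrylate 9-O-acetate (15-O-TBDPS)
Conditions: methacrylic anhydride, Et3N, DMAP (cat.), CH2Cl2, 0 °C → rt
Reagents that add atoms: methacrylic anhydride, CC(=C)C(=O)OC(=O)C(C)=C
Why: DMAP-catalysed (Steglich-type) acylation esterifies the remaining hindered C8 hydroxyl.

Step 18
Reactants: 26 8-O-methacrylate 9-O-acetate (15-O-TBDPS)
Product: 27 target CNP0179134.2
Conditions: HF·pyridine, pyridine, THF, 0 °C → rt
Reagents that add atoms: none
Why: Buffered fluoride desilylation frees the C15 alcohol without acyl migration or conjugate addition to the α-methylene lactone.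

Compound list

1 | 2,3-O-isopropylidene-D-lyxono-1,4-lactone (all-cis) | OC[C@H]1OC(=O)[C@H]2OC(C)(C)O[C@@H]12 | starting material
2 | 2,3-O-isopropylidene-D-lyxaro-1,4-lactone, C5 carboxylic acid (lyxono numbering kept) | OC(=O)[C@H]1OC(=O)[C@H]2OC(C)(C)O[C@@H]12 | intermediate
3 | methyl ester of 2 | COC(=O)[C@H]1OC(=O)[C@H]2OC(C)(C)O[C@@H]12 | intermediate
4 | (S)-5-(hydroxymethyl)furan-2(5H)-one | O=C1C=C[C@@H](CO)O1 | starting material
5 | lithium salt of the opened lactone: cis-2,2-dimethyl-1,3-dioxolane-4-carboxylate whose C5 bears CH(OH)CO2Me | [Li+].[O-]C(=O)[C@H]1OC(C)(C)O[C@H]1[C@H](O)C(=O)OC | intermediate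
6 | Giese adduct: trans-4,5-disubstituted γ-butyrolactone (C6 CH2OH; C7) carrying the trans-dioxolane (C8/C9) and the C10 hydroxy methyl ester; C6–C9 configured as in the target | OC[C@H]1OC(=O)C[C@@H]1[C@@H]1OC(C)(C)O[C@H]1[C@H](O)C(=O)OC | intermediate
7 | C5 aldehyde of 6 | O=C[C@H]1OC(=O)C[C@@H]1[C@@H]1OC(C)(C)O[C@H]1[C@H](O)C(=O)OC | intermediate
8 | (4-bromobutyl)triphenylphosphonium bromide | BrCCCC[P+](c1ccccc1)(c1ccccc1)c1ccccc1.[Br-] | starting material
9 | [4-(tritylsulfanyl)butyl]triphenylphosphonium bromide | [Br-].c1ccccc1C(c1ccccc1)(c1ccccc1)SCCCC[P+](c1ccccc1)(c1ccccc1)c1ccccc1 | intermediate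
10 | 2-(triphenyl-λ5-phosphanylidene)-5-(tritylsulfanyl)pentanal | O=CC(CCCSC(c1ccccc1)(c1ccccc1)c1ccccc1)=P(c1ccccc1)(c1ccccc1)c1ccccc1 | intermediate
11 | enal: C4=C5 with CHO (C15) trans to C6, C4 carrying the 3-(tritylsulfanyl)propyl chain (C3–C1) | O=C/C(CCCSC(c1ccccc1)(c1ccccc1)c1ccccc1)=C/[C@H]1OC(=O)C[C@@H]1[C@@H]1OC(C)(C)O[C@H]1[C@H](O)C(=O)OC | intermediate
12 | C15 allylic alcohol from 11 | OC/C(CCCSC(c1ccccc1)(c1ccccc1)c1ccccc1)=C/[C@H]1OC(=O)C[C@@H]1[C@@H]1OC(C)(C)O[C@H]1[C@H](O)C(=O)OC | intermediate
13 | C15 TBDPS ether of 12 | CC(C)(C)[Si](c1ccccc1)(c1ccccc1)OC/C(CCCSC(c1ccccc1)(c1ccccc1)c1ccccc1)=C/[C@H]1OC(=O)C[C@@H]1[C@@H]1OC(C)(C)O[C@H]1[C@H](O)C(=O)OC | intermediate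
14 | C10 triflate of 13 | CC(C)(C)[Si](c1ccccc1)(c1ccccc1)OC/C(CCCSC(c1ccccc1)(c1ccccc1)c1ccccc1)=C/[C@H]1OC(=O)C[C@@H]1[C@@H]1OC(C)(C)O[C@H]1[C@H](OS(=O)(=O)C(F)(F)F)C(=O)OC | intermediate
15 | C1 thiol (C10 triflate) | CC(C)(C)[Si](c1ccccc1)(c1ccccc1)OC/C(CCCS)=C/[C@H]1OC(=O)C[C@@H]1[C@@H]1OC(C)(C)O[C@H]1[C@H](OS(=O)(=O)C(F)(F)F)C(=O)OC | intermediate
16 | eleven-membered cyclic sulfide (ring S, C1–C10; C10 inverted, bearing CO2Me) | CC(C)(C)[Si](c1ccccc1)(c1ccccc1)OC/C1=C/[C@H]2OC(=O)C[C@@H]2[C@@H]2OC(C)(C)O[C@H]2[C@H](C(=O)OC)SCCC1 | intermediate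
17 | eleven-membered cyclic sulfone (α-sulfonyl ester) | CC(C)(C)[Si](c1ccccc1)(c1ccccc1)OC/C1=C/[C@H]2OC(=O)C[C@@H]2[C@@H]2OC(C)(C)O[C@H]2C(C(=O)OC)S(=O)(=O)CCC1 | intermediate
18 | α-chloro sulfone (Cl on C10) | CC(C)(C)[Si](c1ccccc1)(c1ccccc1)OC/C1=C/[C@H]2OC(=O)C[C@@H]2[C@@H]2OC(C)(C)O[C@H]2C(Cl)(C(=O)OC)S(=O)(=O)CCC1 | intermediate
19 | episulfone (thiirane 1,1-dioxide across C1–C10, cis-fused on the ten-membered ring) | CC(C)(C)[Si](c1ccccc1)(c1ccccc1)OC/C1=C/[C@H]2OC(=O)C[C@@H]2[C@@H]2OC(C)(C)O[C@H]2C2(C(=O)OC)C(CC1)S2(=O)=O | intermediate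
20 | ten-membered carbocycle: ring-cis C1=C10 (CO2Me on C10), ring-cis C4=C5 (CH2OTBDPS on C4), trans 6,12-lactone, 8,9-O-isopropylidene | CC1(C)O[C@H]2[C@H]3CC(=O)O[C@@H]3/C=C(/CO[Si](c3ccccc3)(c3ccccc3)C(C)(C)C)CC/C=C(/C(=O)OC)[C@@H]2O1 | intermediate
21 | C11 dimethylaminomethyl lactone (Mannich base, C11 unassigned) | CC1(C)O[C@H]2[C@H]3C(CN(C)C)C(=O)O[C@@H]3/C=C(/CO[Si](c3ccccc3)(c3ccccc3)C(C)(C)C)CC/C=C(/C(=O)OC)[C@@H]2O1 | intermediate
22 | C11 trimethylammoniomethyl lactone iodide | [I-].CC1(C)O[C@H]2[C@H]3C(C[N+](C)(C)C)C(=O)O[C@@H]3/C=C(/CO[Si](c3ccccc3)(c3ccccc3)C(C)(C)C)CC/C=C(/C(=O)OC)[C@@H]2O1 | intermediate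
23 | α-methylene lactone (C11=C13), 8,9-acetonide, 15-O-TBDPS | CC1(C)O[C@H]2[C@H]3C(=C)C(=O)O[C@@H]3/C=C(/CO[Si](c3ccccc3)(c3ccccc3)C(C)(C)C)CC/C=C(/C(=O)OC)[C@@H]2O1 | intermediate
24 | 8,9-diol, 15-O-TBDPS | O[C@H]1[C@H]2C(=C)C(=O)O[C@@H]2/C=C(/CO[Si](c2ccccc2)(c2ccccc2)C(C)(C)C)CC/C=C(/C(=O)OC)[C@@H]1O | intermediate
25 | 9-O-acetate, 8-OH, 15-O-TBDPS | O[C@H]1[C@H]2C(=C)C(=O)O[C@@H]2/C=C(/CO[Si](c2ccccc2)(c2ccccc2)C(C)(C)C)CC/C=C(/C(=O)OC)[C@@H]1OC(C)=O | intermediate
26 | 8-O-methacrylate 9-O-acetate, 15-O-TBDPS | C=C(C)C(=O)O[C@H]1[C@H]2C(=C)C(=O)O[C@@H]2/C=C(/CO[Si](c2ccccc2)(c2ccccc2)C(C)(C)C)CC/C=C(/C(=O)OC)[C@@H]1OC(C)=O | intermediate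
27 | CNP0179134.2 (6R,7S,8S,9S) | C=C(C)C(=O)O[C@H]1[C@H]2C(=C)C(=O)O[C@@H]2/C=C(/CO)CC/C=C(/C(=O)OC)[C@@H]1OC(C)=O | target

Total step count: 18. Longest linear sequence: 16 (steps 1–4 and 7–18).

Steps most likely to fail

Step 13 (key step). The C10 sulfonyl-ester anion may expel O9 (opening the acetonide) before it is chlorinated. Positive chlorine may also be handed back from C10 to tert-butoxide or to the lactone enolate, so the 1,3-elimination stalls, and excess base may deprotonate the product at C2. The fallback makes the C–Cl bond without any C10 carbanion and runs the rearrangement on an isolated halide. It sets out from sulfide 16: N-chlorosuccinimide in CH2Cl2 at 0 °C should chlorinate the ester-activated C10 through the chlorosulfonium/thionium (Pummerer-type) pathway to give the α-chloro sulfide F1. Buffered mCPBA at −20 °C should oxidise this to the α-chloro sulfone 18, now isolated, and KOtBu in THF at −78 °C then gives 20 through 19, where the route is rejoined.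

Step 11. Intermolecular S-alkylation (oligomers) may outrun closure of the strained eleven-membered ring, or base may eliminate the triflate. The fallback forms the S–C10 bond between two molecules and closes the thiacycle at C4=C5 instead. It sets out from aldehyde 7 and ylide 10. Tf2O/2,6-lutidine converts 7 into the aldehyde triflate F2, and CF3CO2H/iPr3SiH followed by NaHCO3 converts 10 into the thiol ylide F3. F2 and F3 with iPr2NEt at −40 °C should give the sulfide-tethered ylide aldehyde F4 (SN2, inversion at C10). Heating F4 in dilute toluene should close the ring by intramolecular Wittig olefination to the cyclic enal F5, the ring and the stabilised ylide both favouring CHO trans to C6. Luche reduction gives the cyclic allylic alcohol F6, and TBDPSCl/imidazole returns to 16.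

Step 16. The two secondary hydroxyls may be discriminated poorly or in the opposite sense, the acetyl group may migrate from O9 to O8, and the free C8 hydroxyl may translactonise onto C12. If the first acyl group enters at O8, the fallback inverts the order of the two acylations. It sets out from diol 24: methacrylic anhydride (1.1 equiv, Et3N, −20 °C) gives the 8-O-methacrylate F7, and Ac2O/DMAP then acetylates O9 and returns to the route at 26.

Further compounds
F1 | step 13 | α-chloro sulfide (Cl on C10 of the eleven-membered cyclic sulfide) | CC(C)(C)[Si](c1ccccc1)(c1ccccc1)OC/C1=C/[C@H]2OC(=O)C[C@@H]2[C@@H]2OC(C)(C)O[C@H]2C(Cl)(C(=O)OC)SCCC1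
F2 | step 11 | aldehyde triflate (C5 aldehyde, C10 triflate) | O=C[C@H]1OC(=O)C[C@@H]1[C@@H]1OC(C)(C)O[C@H]1[C@H](OS(=O)(=O)C(F)(F)F)C(=O)OC
F3 | step 11 | thiol ylide, 5-sulfanyl-2-(triphenyl-λ5-phosphanylidene)pentanal | O=CC(CCCS)=P(c1ccccc1)(c1ccccc1)c1ccccc1
F4 | step 11 | sulfide-tethered ylide aldehyde (S on C10, inverted) | O=C[C@H]1OC(=O)C[C@@H]1[C@@H]1OC(C)(C)O[C@H]1[C@@H](SCCCC(C=O)=P(c1ccccc1)(c1ccccc1)c1ccccc1)C(=O)OC
F5 | step 11 | eleven-membered cyclic enal (C15 aldehyde) | O=C/C1=C/[C@H]2OC(=O)C[C@@H]2[C@@H]2OC(C)(C)O[C@H]2[C@H](C(=O)OC)SCCC1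
F6 | step 11 | eleven-membered cyclic allylic alcohol (C15 OH) | OC/C1=C/[C@H]2OC(=O)C[C@@H]2[C@@H]2OC(C)(C)O[C@H]2[C@H](C(=O)OC)SCCC1
F7 | step 16 | 8-O-methacrylate, 9-OH, 15-O-TBDPS | C=C(C)C(=O)O[C@H]1[C@H]2C(=C)C(=O)O[C@@H]2/C=C(/CO[Si](c2ccccc2)(c2ccccc2)C(C)(C)C)CC/C=C(/C(=O)OC)[C@@H]1O
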